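The zeta flask at 25 °C read 36% L at 1.33 h, more than the epsilon flask at 10 °C read at 120 min, which was 15%.

common to all: D 29 mM
- zeta: G 20.3 mM; temperature 25 °C; the very flask that is asked about, followed so far
- epsilon: G 30 mM; temperature 10 °C; run made earlier
- flask: G 20.3 mM; temperature 25 °C; time 10 h

zeta run (percent of the D charged)

| time / h | L / % |
|---|---|
| 1.33 | 36 |
| 3.00 | 39 |
| 4.00 | 35 |
| 6.00 | 36 |
| 8.00 | 36 |
| 10.0 | 37 |

epsilon run (percent of the D charged)

| time / min | L / % |
|---|---|
| 15.0 | 2 |
| 30.0 | 0 |
| 50.0 | 2 |
| 60.0 | 4 |
| 80.0 | 6 |
| 120 | 15 |

(readings scatter by 1.5 percentage points)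

- L, in percent of the D first charged, at 10 h
- the remedy with the largest gain of L, or "none" below 2 percentage points (oak / larch / elm / maple / none)
- L present, with what was taken out counted in, in percent of the D first charged, after oak
- L present, with what was taken out counted in, in percent of the D first charged, after elm

- oak: at 10 h take out 90% of the L then present, then wait 10 h
- larch: at 10 h raise the temperature by 25 K, then wait 10 h
- elm: at 10 h add G, 100% of the amount charged, then wait 10 h
- maple: change nothing and wait 10 h more

- L that was removed still counts
- additions bring no volume worth counting

The zeta readings average 36.5%. That is 0.521 of cL made per cG charged; call this the yield of G. Two chemists dispute what this number is.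

The first calls it a fixed price. G is the limiting reagent, this chemist says. Two G buy one L, which caps L at 35.0% of D, close to the plateau. So a new charge of G buys the same again.

The second calls it a share that moves with the flask. Epsilon shows a lag: L read 4% at 60.0 min and 15% at 120 min. That is 3.75 times as much in twice the time, though each reading is good to 1.5 percentage points. So L grows from something that must build up first, this chemist says, and a second charge of G would meet that stock ready. Its yield should then exceed 0.521.

My own reckoning at a fixed yield puts elm at 73.0%. The forecast takes the first side with a slightly lower number: 36.5% now, elm as the best remedy, 36.5% after oak and 71% after elm. In its words, “Fresh G should give about another 35 %, reaching about 71 %”.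

    D → E (k = 0.0140 min⁻¹, Ea = 92.0 kJ mol⁻¹)
    G → Z (k = 0.170 min⁻¹, Ea = 90.0 kJ mol⁻¹)
    E + Z → L (k = 3.50 M⁻¹ min⁻¹, Ea = 67.0 kJ mol⁻¹)
    Z → Q (k = 0.0160 min⁻¹, Ea = 89.0 kJ mol⁻¹)
    (constants at 25 °C)

The flask gives 37.0% now, elm as the best remedy, 37.0% after oak and 84.7% after elm. At 10.0 h the flask holds cQ of 9.58 mM beside cL of 10.7 mM, together 20.3 mM, against 20.3 mM of G charged. The first chemist's price stands for this flask's first charge: 0.528 against 0.521. The elm charge earned a yield of 0.681. The neighbour with 73 mM of D, on the same G, gave 19.8% L, a yield of 0.712.

The earlier runs and the new flask are calculated for substances that don't exist; noise was put on by code.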